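Each flask is charged with twice as much first nucleophile as substrate, and the flasks differ in temperature.

all flasks: substrate 40 mM; first nucleophile 80.0 mM; second nucleophile 72.0 mM; capture agent 4.00 mM; time 12 d

| run | temperature |
|---|---|
| grey | 90 °C |
| violet | 50 °C |
| teal | 70 °C |

    substrate → open intermediate (k1 = 0.148 h⁻¹, Ea1 = 106 kJ mol⁻¹)
    first nucleophile + open intermediate → target (k2 = 31.8 L mol⁻¹ h⁻¹, Ea2 = 73.0 kJ mol⁻¹)
    second nucleophile + open intermediate → other capture product (k3 = 3.94 L mol⁻¹ h⁻¹, Ea3 = 60.0 kJ mol⁻¹)
    open intermediate → solvolysis product (k4 = 2.51 h⁻¹, Ea4 = 97.0 kJ mol⁻¹)
    open intermediate + capture agent → trapped intermediate (k5 = 1.01 L mol⁻¹ h⁻¹, Ea5 = 84.0 kJ mol⁻¹)
    (constants at 50 °C)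

- the flask with the highest share of target in all that became target or other capture product or solvolysis product or trapped intermediate ("all alike" if they lie within 1.5 percentage points) (grey / violet / teal / all alike)
- share of target in all that became target or other capture product or solvolysis product or trapped intermediate, grey
- share of target in all that became target or other capture product or solvolysis product or trapped intermediate, violet
- share of target in all that became target or other capture product or solvolysis product or trapped intermediate, teal

- the constants hold at 50 °C; other temperatures follow from the activation energies

In violet the substrate has a half-life of 4.68 h, far shorter than the 12 d of the run, and its activation energy of 106 kJ mol⁻¹ makes it quicker in the warmer flasks. So we count every substrate molecule as having passed through the open intermediate, and the share of target becomes a question of which exit that intermediate takes.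

We hold [second nucleophile] and [capture agent] at their charges, which makes those exits pseudo-first-order. One number then carries the competition: the break-even concentration, the summed pseudo-first-order rate constants of the exits that do not give target, divided by the rate constant of capture by first nucleophile. It is the [first nucleophile] at which target takes half of the open intermediate, and the share at any moment is [first nucleophile] / ([first nucleophile] + break-even concentration).

In violet the break-even concentration is 88.0 mM, so the charge gives a starting share of 47.6%. The share then falls as target formation uses up first nucleophile, and we compute this as a small correction. On average [first nucleophile] lies lower by the fraction 11.9%. A share s loses s(1 − s) times such a fraction, which is 3 percentage points, and that leaves 44.7%.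

The second way is the integrated balance. If x of first nucleophile is consumed, the substrate charge must equal x plus the break-even concentration times ln(B / (B − x)), where B is the charge of first nucleophile. With x at 17.9 mM the second term is 22.2 mM, and the sum is 40.1 mM against the 40 mM charged, so the linear correction stands up against the integral, though both rest on the same break-even concentration.

From violet to grey, solvolysis speeds up 53 times. The logarithm of such a factor scales with activation energy, so capture by first nucleophile speeds up 19.9 times. The break-even concentration in grey therefore rises to 217 mM, the starting share is 27.0%, and the same correction gives 25.6%, less than in violet. Teal lies between them in temperature, so we place it between them in share, without a number, and we name violet.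

The forecast named violet, with 25.7% for grey, 44.6% for violet and 34.3% for teal, on the ground that “Solvolysis has a much higher activation energy than capture by the first nucleophile, so heating favours it”.

The run gives violet the highest share: 44.6% there, 25.7% in grey and 34.3% in teal. In violet at 0.195 d, open intermediate passes to solvolysis product 1.1 times as fast as to target, and at the end of that flask [first nucleophile] stands at 78% of its charge, which is 62.2 mM, below the break-even concentration of 88.0 mM. A neighbour like violet but with 290 mM of second nucleophile has a break-even concentration of 115 mM, a starting share of 41.0%, and a corrected share of 38.5%; that flask ends at 38.6%.

(Its constants are those of an exercise; no experiment stands behind them.)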